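The route rests on disconnecting the C9–C10 bond of the seven-membered ring (C10 carries the exocyclic methylene, C9 the ring acetoxy group). This C10(=CH2)–C9(O) allylic alcohol motif is the retron of an alkenyl-metal addition to an aldehyde, so an intramolecular Nozaki–Hiyama–Kishi reaction closes the cycloheptane onto the preformed cyclopentene, creates the exocyclic alkene and sets C9 in one operation. Its precursor is a 1-methylcyclopentene whose adjacent ring carbons C1 and C5 carry, trans to each other, a 1-iodovinyl group and the stereodefined C6–C9 chain ending in an aldehyde. It is assembled by an asymmetric conjugate addition/aldol three-component coupling on cyclopentenone.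

Key step: step 16

Numbering used throughout (target numbering): C1 and C5 are the ring-fusion carbons; C2, C3, C4 (bearing CH3) complete the cyclopentene; C6 (OH), C7 (side chain), C8, C9 (OAc), C10 (=CH2) complete the seven-membered ring; C11 (CH3) and C12 (OAc) are the first two side-chain carbons. The target is (1R,5S,6R,7S,9R,11S,12S) with a trans ring fusion.

Assumption: in step 9 the enantiomer of the chiral carbene ligand is the one that delivers the alkenyl group to the enone face giving the 3R enolate 20; the mirror-image ligand is used if the sense of induction proves opposite.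

Step 1
Reactants: 1 4-methylpent-3-en-1-ol
Product: 2 4-methylpent-3-enal
Conditions: Dess–Martin periodinane, NaHCO3, CH2Cl2, 0 °C → rt
Reagents that add atoms: none
Why: Dess–Martin oxidation of the primary alcohol under buffered, non-basic conditions should stop at the aldehyde without moving the β,γ-double bond into conjugation, and no stereocentre is formed.

Step 2
Reactants: 2 4-methylpent-3-enal; 3 cis-but-2-ene
Product: 6 (3S,4S)-3,7-dimethylocta-1,6-dien-4-ol, via crotylborane 4 (not isolated), via borinate ester 5 (not isolated)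
Conditions: 3, n-BuLi, KOt-Bu, THF, −78 → −45 °C; (+)-Ipc2BOMe [from (−)-α-pinene], −78 °C; BF3·OEt2; 2, −78 °C; then NaOH, H2O2
Reagents that add atoms: none
Why: Brown crotylboration through a closed chair-like transition state, in which the Z geometry of 4 gives the syn methyl/hydroxyl relationship and the isopinocampheyl groups from (−)-α-pinene direct the crotyl group to the Re face of 2, so that C11 and C12 are set (both S).

Step 3
Reactants: 6 (3S,4S)-3,7-dimethylocta-1,6-dien-4-ol
Product: 8 (3S,4S)-3,7-dimethyloct-6-ene-1,4-diol, via organoborane 7 (not isolated)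
Conditions: 9-BBN (2.2 equiv), THF, 0 °C → rt; then NaOH, H2O2, 0 °C
Reagents that add atoms: hydrogen peroxide, OO
Why: Hydroboration–oxidation with the bulky 9-BBN should be selective for the monosubstituted alkene over the trisubstituted one and place boron on the terminal carbon, giving the primary alcohol without touching the stereocentres.

Step 4
Reactants: 8 (3S,4S)-3,7-dimethyloct-6-ene-1,4-diol
Product: 10 (4S,5S)-4-methyl-5-(3-methylbut-2-en-1-yl)oxolan-2-one, via lactol 9 (not isolated)
Conditions: TEMPO (cat.), PhI(OAc)2, CH2Cl2, rt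
Reagents that add atoms: none
Why: Oxidative lactonisation of a 1,4-diol, in which the nitroxyl oxidant takes the primary alcohol to the aldehyde, this closes to lactol 9 and is oxidised on to the γ-lactone, whose cis 4-methyl/5-alkyl relationship follows from the syn crotylation.

Step 5
Reactants: 10 (4S,5S)-4-methyl-5-(3-methylbut-2-en-1-yl)oxolan-2-one; 11 2-(tert-butyldimethylsilyloxy)ethyl trifluoromethanesulfonate
Product: 13 (3S,4S,5S)-3-[2-(tert-butyldimethylsilyloxy)ethyl]-4-methyl-5-(3-methylbut-2-en-1-yl)oxolan-2-one, via lithium enolate 12 (not isolated)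
Conditions: LiN(i-Pr)2, THF, −78 °C; then 11, DMPU, −78 → −40 °C
Reagents that add atoms: none
Why: Lactone enolate alkylation in which the primary triflate attacks enolate 12 on the face anti to the adjacent ring methyl group (and to the cis C5 substituent), setting C7 of the target trans to that methyl group and bringing in C8 and C9.

Step 6
Reactants: 13 (3S,4S,5S)-3-[2-(tert-butyldimethylsilyloxy)ethyl]-4-methyl-5-(3-methylbut-2-en-1-yl)oxolan-2-one
Product: 14 (2S,3S,4S)-2-[2-(tert-butyldimethylsilyloxy)ethyl]-4-hydroxy-N-methoxy-N,3,6-trimethylhept-5-enamide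
Conditions: MeNH(OMe)·HCl, AlMe3, CH2Cl2, 0 °C → rt
Reagents that add atoms: N,O-dimethylhydroxylamine hydrochloride, CNOC.Cl
Why: Aminolysis of the lactone by the aluminium amide (formation of an N-methoxy-N-methylamide) opens the ring without touching the α-stereocentre and frees the C12 hydroxyl.

Step 7
Reactants: 14 (2S,3S,4S)-2-[2-(tert-butyldimethylsilyloxy)ethyl]-4-hydroxy-N-methoxy-N,3,6-trimethylhept-5-enamide
Product: 15 (2S,3S,4S)-4-acetoxy-2-[2-(tert-butyldimethylsilyloxy)ethyl]-N-methoxy-N,3,6-trimethylhept-5-enamide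
Conditions: Ac2O, Et3N, DMAP (cat.), CH2Cl2, 0 °C
Reagents that add atoms: acetic anhydride, CC(=O)OC(C)=O
Why: DMAP-catalysed acylation of the secondary alcohol installs the C12 acetate of the target early and blocks relactonisation, with retention at C12.

Step 8
Reactants: 15 (2S,3S,4S)-4-acetoxy-2-[2-(tert-butyldimethylsilyloxy)ethyl]-N-methoxy-N,3,6-trimethylhept-5-enamide
Product: 16 (2S,3S,4S)-4-acetoxy-2-[2-(tert-butyldimethylsilyloxy)ethyl]-3,6-dimethylhept-5-enal
Conditions: Cp2Zr(H)Cl, THF, rt; then H2O/SiO2
Reagents that add atoms: none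
Why: Hydrozirconation-type reduction of the N-methoxy-N-methylamide gives a zirconated hemiaminal that collapses to the aldehyde on work-up, a chemoselective amide-to-aldehyde reduction that should spare the acetate, silyl ether and trisubstituted alkene and not epimerise the α-stereocentre under these neutral conditions.

Step 9
Reactants: 17 cyclopent-2-en-1-one; 18 ethynyltrimethylsilane; 16 (2S,3S,4S)-4-acetoxy-2-[2-(tert-butyldimethylsilyloxy)ethyl]-3,6-dimethylhept-5-enal
Product: 21 (2R,3R)-2-[(1R,2S,3S,4S)-4-acetoxy-2-[2-(tert-butyldimethylsilyloxy)ethyl]-1-hydroxy-3,6-dimethylhept-5-en-1-yl]-3-[1-(trimethylsilyl)vinyl]cyclopentan-1-one, via alkenylalane 19 (not isolated), via aluminium enolate 20 (not isolated)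
Conditions: 18, i-Bu2AlH, hexanes/THF, 55 °C; then Cu(OTf)2 (5 mol %), chiral sulfonate-bearing imidazolinium salt (carbene precursor, 6 mol %), 17 (slight excess over 19), THF, −78 → −30 °C; then 16, −78 °C; aq. NH4Cl
Reagents that add atoms: none
Why: Three-component conjugate addition/aldol coupling, in which hydroalumination of 18 places aluminium on the silicon-bearing carbon (19), the copper–carbene-catalysed asymmetric conjugate addition of this silicon-substituted alkenylaluminium to the cyclic enone sets C1, and the aluminium (E)-enolate 20 adds to 16 anti to the new C1 substituent (C5 trans to C1) through a closed chair-like transition state (anti C5/C6) and anti to the larger C11 branch of the α-branched aldehyde (C6/C7 syn by 1,2-induction), the combination favoured for an (E)-enolate.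

Step 10
Reactants: 21 aldol adduct
Product: 22 C6 tert-butyldimethylsilyl ether of 21 (target numbering 1R,5R,6R,7S,11S,12S)
Conditions: t-BuMe2SiOTf, 2,6-lutidine, CH2Cl2, −78 °C
Reagents that add atoms: tert-butyldimethylsilyl trifluoromethanesulfonate, CC(C)(C)[Si](C)(C)OS(=O)(=O)C(F)(F)F
Why: Silylation of the β-hydroxy ketone with a silyl triflate and a hindered base at low temperature should be faster than retro-aldol cleavage or dehydration and protects the C6 hydroxyl for the rest of the route.

Step 11
Reactants: 22 C6 silyl ether ketone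
Product: 24 C4 enol triflate with the C3=C4 double bond (cyclopent-1-en-1-yl trifluoromethanesulfonate; substituents as in 22), via potassium enolate 23 (not isolated)
Conditions: KN(SiMe3)2, PhNTf2, THF, −78 °C
Reagents that add atoms: N-phenylbis(trifluoromethanesulfonimide), O=S(=O)(N(c1ccccc1)S(=O)(=O)C(F)(F)F)C(F)(F)F
Why: Kinetic enol triflate formation, in which the bulky amide base removes a proton from the unhindered C3 methylene rather than from the C5 methine (whose enolate could expel the C6 silyloxy group) or the acetate, and enolate 23 is O-sulfonylated without change at any stereocentre.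

Step 12
Reactants: 24 enol triflate
Product: 25 1-methylcyclopentene (C3=C4, C4–CH3) carrying at C5 the C6–C9/C11–C15 chain (6-O-TBS, 9-O-TBS, 12-OAc) and at C1 the 1-(trimethylsilyl)vinyl group (1R,5S,6R,7S,11S,12S)
Conditions: MeZnCl, Pd(PPh3)4 (cat.), THF, 0 °C → rt
Reagents that add atoms: methylzinc chloride, C[Zn]Cl
Why: Negishi coupling of the enol triflate installs the C4 methyl group and fixes the C3=C4 alkene, the organozinc reagent tolerating the acetate and the alkenylsilane being inert to the zerovalent palladium catalyst.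

Step 13
Reactants: 25 alkenylsilane
Product: 26 1-iodovinyl compound (C10–I, C10=CH2; otherwise as 25)
Conditions: NIS, 2,6-lutidine, MeCN/ClCH2CN, 0 °C
Reagents that add atoms: N-iodosuccinimide, O=C1CCC(=O)N1I
Why: Iododesilylation, an electrophilic ipso-substitution of the alkenylsilane that under buffered conditions in a polar nitrile solvent is expected to outpace iodonium formation at the two trisubstituted alkenes and leaves the 1,1-disubstituted double bond in place.

Step 14
Reactants: 26 alkenyl iodide bis-silyl ether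
Product: 27 C9 primary alcohol (6-O-TBS and 12-OAc retained)
Conditions: HF·pyridine, pyridine, THF, 0 °C
Reagents that add atoms: none
Why: Selective protecting-group removal, since buffered fluoride cleaves the unhindered primary silyl ether much faster than the secondary C6 silyl ether flanked by two stereocentres, while the acetate and alkenyl iodide are stable.

Step 15
Reactants: 27 primary alcohol
Product: 28 C9 aldehyde with the C10 alkenyl iodide (seco-9,10 precursor; 1R,5S,6R,7S,11S,12S)
Conditions: Dess–Martin periodinane, NaHCO3, CH2Cl2, rt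
Reagents that add atoms: none
Why: Dess–Martin oxidation gives the aldehyde under neutral conditions compatible with the alkenyl iodide, acetate and silyl ether, and the new aldehyde has no α-stereocentre to lose.

Step 16
Reactants: 28 iodo aldehyde
Product: 30 (1R,5S,6R,7S,9R,11S,12S)-12-acetoxy-6-(tert-butyldimethylsilyloxy)-9-hydroxy hydroazulene with the C10 exocyclic methylene, via alkenylchromium species 29 (not isolated)
Conditions: CrCl2 (excess), NiCl2 (cat.), DMSO/THF, rt, high dilution
Reagents that add atoms: none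
Why: Zerovalent nickel (formed from NiCl2 and CrCl2) inserts into the C10–I bond, the alkenyl group passes to trivalent chromium (29), and this alkenylchromium adds to the tethered C9 aldehyde; the closest known reaction type is the intramolecular Nozaki–Hiyama–Kishi coupling of an alkenyl iodide with an aldehyde, established for medium rings and 2-methylenecycloalkanols. The seven-membered ring is closed by 1,2-addition of the C10 alkenyl carbon to the C9 carbonyl (7-exo-trig with respect to C=O), and a 1,1-disubstituted alkenyl unit raises no alkene-geometry issue. The only new stereocentre is C9: the trans C1/C5 ring fusion and the pseudo-equatorial C7 side chain and C6 silyloxy group define a chair-like transition state, and the four-centre C–Cr···O=C arrangement places the carbinol oxygen pseudo-axial, on the face of H-1 and anti to the C7 chain, which also avoids allylic 1,3-strain with the exocyclic methylene, so the 9R alcohol should predominate. The step needs chemoselectivity for the alkenyl iodide over acetate, silyl ether and trisubstituted alkenes, which the weakly basic organochromium reagent secures, and ring closure over oligomerisation, which high dilution secures. The aldehyde has no α-stereocentre, so no epimerisation is possible.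

Step 17
Reactants: 30 C9 alcohol
Product: 31 9,12-diacetate 6-O-tert-butyldimethylsilyl ether
Conditions: Ac2O, pyridine, DMAP (cat.), CH2Cl2, rt
Reagents that add atoms: acetic anhydride, CC(=O)OC(C)=O
Why: DMAP-catalysed acetylation of the only free hydroxyl (allylic, C9) proceeds with retention of configuration.

Step 18
Reactants: 31 diacetate silyl ether
Product: 32 target, (1R,5S,6R,7S,9R)-7-[(2S,3S)-3-acetoxy-6-methylhept-5-en-2-yl]-6-hydroxy-4-methyl-10-methylidenebicyclo[5.3.0]dec-3-en-9-yl acetate (target numbering)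
Conditions: HF·pyridine, pyridine, THF, rt
Reagents that add atoms: none
Why: Protecting-group removal with buffered HF·pyridine should cleave the remaining secondary silyl ether and free the C6 hydroxyl without the acyl migration or allylic acetate ionisation that basic fluoride sources could provoke.

Compound list

1 | 4-methylpent-3-en-1-ol | CC(C)=CCCO | starting material
2 | 4-methylpent-3-enal | CC(C)=CCC=O | intermediate
3 | cis-but-2-ene | C/C=C\C | starting material
4 | (Z)-but-2-en-1-ylbis(isopinocampheyl)borane (isopinocampheyl from (−)-α-pinene) | C/C=C\CB([C@H]1C[C@H]2C[C@@H]([C@@H]1C)C2(C)C)[C@H]1C[C@H]2C[C@@H]([C@@H]1C)C2(C)C | intermediate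
5 | bis(isopinocampheyl)borinate ester of 6 | C=C[C@H](C)[C@H](CC=C(C)C)OB([C@H]1C[C@H]2C[C@@H]([C@@H]1C)C2(C)C)[C@H]1C[C@H]2C[C@@H]([C@@H]1C)C2(C)C | intermediate
6 | (3S,4S)-3,7-dimethylocta-1,6-dien-4-ol | C=C[C@H](C)[C@H](CC=C(C)C)O | intermediate
7 | bis-borylated hydroboration adduct of 6 (C1–B and O–B, both 9-borabicyclo[3.3.1]nonyl) | B1(CC[C@H](C)[C@H](CC=C(C)C)OB2C3CCCC2CCC3)C2CCCC1CCC2 | intermediate
8 | (3S,4S)-3,7-dimethyloct-6-ene-1,4-diol | OCC[C@H](C)[C@H](CC=C(C)C)O | intermediate
9 | (4S,5S)-4-methyl-5-(3-methylbut-2-en-1-yl)oxolan-2-ol (lactol, anomer mixture) | OC1C[C@H](C)[C@H](CC=C(C)C)O1 | intermediate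
10 | (4S,5S)-4-methyl-5-(3-methylbut-2-en-1-yl)oxolan-2-one | O=C1C[C@H](C)[C@H](CC=C(C)C)O1 | intermediate
11 | 2-(tert-butyldimethylsilyloxy)ethyl trifluoromethanesulfonate | CC(C)(C)[Si](C)(C)OCCOS(=O)(=O)C(F)(F)F | starting material
12 | lithium enolate of lactone 10 | [Li]OC1=C[C@H](C)[C@H](CC=C(C)C)O1 | intermediate
13 | (3S,4S,5S)-3-[2-(tert-butyldimethylsilyloxy)ethyl]-4-methyl-5-(3-methylbut-2-en-1-yl)oxolan-2-one | O=C1[C@@H](CCO[Si](C)(C)C(C)(C)C)[C@H](C)[C@H](CC=C(C)C)O1 | intermediate
14 | (2S,3S,4S)-2-[2-(tert-butyldimethylsilyloxy)ethyl]-4-hydroxy-N-methoxy-N,3,6-trimethylhept-5-enamide | CON(C)C(=O)[C@@H](CCO[Si](C)(C)C(C)(C)C)[C@H](C)[C@H](CC=C(C)C)O | intermediate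
15 | (2S,3S,4S)-4-acetoxy-2-[2-(tert-butyldimethylsilyloxy)ethyl]-N-methoxy-N,3,6-trimethylhept-5-enamide | CON(C)C(=O)[C@@H](CCO[Si](C)(C)C(C)(C)C)[C@H](C)[C@H](CC=C(C)C)OC(C)=O | intermediate
16 | (2S,3S,4S)-4-acetoxy-2-[2-(tert-butyldimethylsilyloxy)ethyl]-3,6-dimethylhept-5-enal | O=C[C@@H](CCO[Si](C)(C)C(C)(C)C)[C@H](C)[C@H](CC=C(C)C)OC(C)=O | intermediate
17 | cyclopent-2-en-1-one | O=C1C=CCC1 | starting material
18 | ethynyltrimethylsilane | C#C[Si](C)(C)C | starting material
19 | diisobutyl[1-(trimethylsilyl)vinyl]aluminium | C=C([Si](C)(C)C)[Al](CC(C)C)CC(C)C | intermediate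
20 | diisobutylaluminium enolate of (R)-3-[1-(trimethylsilyl)vinyl]cyclopentanone (C1=C2 enolate) | C=C([Si](C)(C)C)[C@H]1C=C(O[Al](CC(C)C)CC(C)C)CC1 | intermediate
21 | (2R,3R)-2-[(1R,2S,3S,4S)-4-acetoxy-2-[2-(tert-butyldimethylsilyloxy)ethyl]-1-hydroxy-3,6-dimethylhept-5-en-1-yl]-3-[1-(trimethylsilyl)vinyl]cyclopentan-1-one | CC(C)(C)[Si](C)(C)OCC[C@@H]([C@H](C)[C@H](CC=C(C)C)OC(C)=O)[C@@H](O)[C@@H]1C(=O)CC[C@H]1C(=C)[Si](C)(C)C | intermediate
22 | C6 tert-butyldimethylsilyl ether of 21 (target numbering 1R,5R,6R,7S,11S,12S) | CC(C)(C)[Si](C)(C)OCC[C@@H]([C@H](C)[C@H](CC=C(C)C)OC(C)=O)[C@@H](O[Si](C)(C)C(C)(C)C)[C@@H]1C(=O)CC[C@H]1C(=C)[Si](C)(C)C | intermediate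
23 | potassium enolate of 22 (C3=C4 enolate) | CC(C)(C)[Si](C)(C)OCC[C@@H]([C@H](C)[C@H](CC=C(C)C)OC(C)=O)[C@@H](O[Si](C)(C)C(C)(C)C)[C@@H]1C(O[K])=CC[C@H]1C(=C)[Si](C)(C)C | intermediate
24 | C4 enol trifluoromethanesulfonate of 22 (C3=C4) | CC(C)(C)[Si](C)(C)OCC[C@@H]([C@H](C)[C@H](CC=C(C)C)OC(C)=O)[C@@H](O[Si](C)(C)C(C)(C)C)[C@@H]1C(OS(=O)(=O)C(F)(F)F)=CC[C@H]1C(=C)[Si](C)(C)C | intermediate
25 | 4-methylcyclopent-3-ene with C1 1-(trimethylsilyl)vinyl group and C5 chain (6-O-TBS, 9-O-TBS, 12-OAc; 1R,5S,6R,7S,11S,12S) | CC(C)(C)[Si](C)(C)OCC[C@@H]([C@H](C)[C@H](CC=C(C)C)OC(C)=O)[C@@H](O[Si](C)(C)C(C)(C)C)[C@@H]1C(C)=CC[C@H]1C(=C)[Si](C)(C)C | intermediate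
26 | 1-iodovinyl analogue of 25 (C10–I) | CC(C)(C)[Si](C)(C)OCC[C@@H]([C@H](C)[C@H](CC=C(C)C)OC(C)=O)[C@@H](O[Si](C)(C)C(C)(C)C)[C@@H]1C(C)=CC[C@H]1C(I)=C | intermediate
27 | C9 primary alcohol from 26 | OCC[C@@H]([C@H](C)[C@H](CC=C(C)C)OC(C)=O)[C@@H](O[Si](C)(C)C(C)(C)C)[C@@H]1C(C)=CC[C@H]1C(I)=C | intermediate
28 | C9 aldehyde with C10 alkenyl iodide (cyclisation precursor) | O=CC[C@@H]([C@H](C)[C@H](CC=C(C)C)OC(C)=O)[C@@H](O[Si](C)(C)C(C)(C)C)[C@@H]1C(C)=CC[C@H]1C(I)=C | intermediate
29 | C10 alkenylchromium dichloride (trivalent chromium) derived from 28 | O=CC[C@@H]([C@H](C)[C@H](CC=C(C)C)OC(C)=O)[C@@H](O[Si](C)(C)C(C)(C)C)[C@@H]1C(C)=CC[C@H]1C(=C)[Cr](Cl)Cl | intermediate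
30 | (1R,5S,6R,7S,9R,11S,12S)-12-acetoxy-6-(tert-butyldimethylsilyloxy)-9-hydroxy hydroazulene with C10 exocyclic methylene | C=C1[C@H](O)C[C@@H]([C@H](C)[C@H](CC=C(C)C)OC(C)=O)[C@@H](O[Si](C)(C)C(C)(C)C)[C@@H]2C(C)=CC[C@@H]12 | intermediate
31 | 9,12-diacetate 6-O-tert-butyldimethylsilyl ether | C=C1[C@H](OC(C)=O)C[C@@H]([C@H](C)[C@H](CC=C(C)C)OC(C)=O)[C@@H](O[Si](C)(C)C(C)(C)C)[C@@H]2C(C)=CC[C@@H]12 | intermediate
32 | target, (1R,5S,6R,7S,9R,11S,12S)-9,12-diacetoxy-6-hydroxy compound | C=C1[C@H](OC(C)=O)C[C@@H]([C@H](C)[C@H](CC=C(C)C)OC(C)=O)[C@@H](O)[C@@H]2C(C)=CC[C@@H]12 | target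

Total step count: 18. Longest linear sequence: 18 steps (1 → 32); compounds 3, 11, 17 and 18 enter as purchased materials.

Steps most likely to fail

Step 9 is the riskiest. The bulky α-silylalkenyl group may add to the unsubstituted enone with insufficient enantioface selectivity, the aluminium enolate may oligomerise with excess enone, and the aldol addition may show low diastereoselectivity or epimerise the α-branched aldehyde. The fallback replaces catalyst control by substrate control from the chiral pool; it sets out from 16 and comes back to the route at 22. The organocopper reagent from (1-bromovinyl)trimethylsilane (t-BuLi; CuI, PBu3) is added to purchased (S)-4-(tert-butyldimethylsilyloxy)cyclopent-2-en-1-one F1, anti to the silyloxy group, and the enolate is trapped with 16 to give the all-trans aldol adduct F2. Silylation (t-BuMe2SiOTf, 2,6-lutidine) gives the C6 silyl ether F3, DBU eliminates the ring β-silyloxy group to give the cyclopentenone F4, and conjugate reduction with [(Ph3P)CuH]6 gives 22.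

Step 16 may close the ring with poor facial selectivity at the aldehyde, giving a mixture of C9 epimers. The fallback replaces substrate control by reagent control; it sets out from the epimer mixture of 30 and comes back at 30. Dess–Martin oxidation gives the cross-conjugated C9 enone F5, and Corey–Bakshi–Shibata reduction ((S)-2-methyl-oxazaborolidine catalyst, catecholborane, toluene, −78 °C), with the alkenyl branch as the large group, should give the 9R alcohol 30.

Step 5 may suffer from slow C-alkylation of the lactone enolate by the β-oxygenated electrophile, with competing elimination of the triflate or proton transfer to the product. The fallback replaces the substitution by an aldol condensation/conjugate reduction sequence; it sets out from 10 and comes back at 13. The lithium enolate of 10 is added to (tert-butyldimethylsilyloxy)acetaldehyde to give the β-hydroxy lactone F6, and mesylation and elimination (MsCl, Et3N; DBU) give the α-alkylidene lactone F7. Conjugate reduction with [(Ph3P)CuH]6 followed by base equilibration (DBU) to the more stable 3,4-trans isomer gives 13.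

Further compounds
F1 | step 9 | (S)-4-(tert-butyldimethylsilyloxy)cyclopent-2-en-1-one | O=C1C=C[C@@H](O[Si](C)(C)C(C)(C)C)C1
F2 | step 9 | all-trans aldol adduct, analogue of 21 with a tert-butyldimethylsilyloxy group at C2 | CC(C)(C)[Si](C)(C)OCC[C@@H]([C@H](C)[C@H](CC=C(C)C)OC(C)=O)[C@@H](O)[C@@H]1C(=O)C[C@H](O[Si](C)(C)C(C)(C)C)[C@H]1C(=C)[Si](C)(C)C
F3 | step 9 | C6 tert-butyldimethylsilyl ether of F2 | CC(C)(C)[Si](C)(C)OCC[C@@H]([C@H](C)[C@H](CC=C(C)C)OC(C)=O)[C@@H](O[Si](C)(C)C(C)(C)C)[C@@H]1C(=O)C[C@H](O[Si](C)(C)C(C)(C)C)[C@H]1C(=C)[Si](C)(C)C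
F4 | step 9 | C2=C3 cyclopentenone formed from F3 by loss of the ring silyloxy group | CC(C)(C)[Si](C)(C)OCC[C@@H]([C@H](C)[C@H](CC=C(C)C)OC(C)=O)[C@@H](O[Si](C)(C)C(C)(C)C)[C@@H]1C(=O)C=C[C@H]1C(=C)[Si](C)(C)C
F5 | step 16 | C9 ketone (10-methylidene enone) from the C9 epimers of 30 | C=C1C(=O)C[C@@H]([C@H](C)[C@H](CC=C(C)C)OC(C)=O)[C@@H](O[Si](C)(C)C(C)(C)C)[C@@H]2C(C)=CC[C@@H]12
F6 | step 5 | 3-[2-(tert-butyldimethylsilyloxy)-1-hydroxyethyl] lactone (aldol adduct of 10, carbinol epimers) | O=C1[C@@H](C(O)CO[Si](C)(C)C(C)(C)C)[C@H](C)[C@H](CC=C(C)C)O1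
F7 | step 5 | 3-[2-(tert-butyldimethylsilyloxy)ethylidene] lactone | O=C1C(=CCO[Si](C)(C)C(C)(C)C)[C@H](C)[C@H](CC=C(C)C)O1
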